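(All runs were generated by integration with constants of no real substance.)

One constant can be read before anything is charged: in the midnight run target falls between 2.00 min and 4.00 min at 0.847 min⁻¹. As a reading, that is a lifetime of 1.18 min, shorter than the 10 min you are allowed, so this flask must be stopped early, and you still need to know what to expect from it.

| flask | substrate | partner | capture agent | remark | time |
|---|---|---|---|---|---|
| noon | 37 mM | 0.65 equiv | 37 mM | run made earlier |  |
| midnight | 37 mM | 2.6 equiv | 37 mM | run made earlier |  |
| flask | 37 mM | 1.30 equiv | 37.0 mM |  | 10 min |

| run | time / min | target / % |
|---|---|---|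
| noon | 0.167 | 1.8 |
| noon | 0.333 | 4.3 |
| noon | 0.667 | 6.0 |
| noon | 1.00 | 3.0 |
| noon | 2.00 | 1.8 |
| noon | 4.00 | 0 |
| noon | 8.00 | 0.2 |
| midnight | 0.167 | 13.3 |
| midnight | 0.333 | 35.5 |
| midnight | 0.667 | 51.0 |
| midnight | 1.00 | 48.9 |
| midnight | 2.00 | 28.3 |
| midnight | 4.00 | 5.2 |
| midnight | 8.00 | 0.9 |

(readings scatter by 1 percentage point)

* the best time, 10 min at the latest, for target
* the amount of target, in percent of the substrate charged, at that time

- what was read earlier has a scatter of 1 percentage point, one standard deviation

My own reckoning takes capture as the fast step and treats it as settled, with each capture agent taking one partner's worth. The flask then has 0.300 of free partner, the equivalents of partner less those of capture agent as fractions of the substrate charge. The noon run, at −0.350, still read 6.0% at its peak, so capture leaks, and I take this figure only as a rough estimate of how much of the substrate passes through target over the whole run, and I expect the peak somewhere below it. Charge the recipe unchanged, and stop the flask near 0.667 min, where both runs read highest.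

The forecast, working from “the geometric midpoint of the two runs”, gives 19% at 0.7 min: a peak estimate, where mine is a rough total passing through target.

The flask gives 22.5% at 0.623 min.

    open intermediate + second intermediate → target (k = 7.40 M⁻¹ s⁻¹)
    substrate → decomposition product (k = 9.30 × 10⁻⁶ s⁻¹)
    target → over-reaction product (k = 0.0150 s⁻¹)
    partner → second intermediate (k = 0.140 s⁻¹)
    2 open intermediate → homo product (k = 0.130 M⁻¹ s⁻¹)
    second intermediate + capture agent → trapped intermediate (k = 18.0 M⁻¹ s⁻¹)
    substrate ⇌ open intermediate (K = 21.0, k = 0.0330 s⁻¹)

At 0.623 min target and over-reaction product in this flask together hold 29.9% of the substrate, and by 10.0 min over-reaction product stands at 33.2%, a little above the 0.300 of free partner. Now take the neighbour with 150 mM of substrate and the same equivalents of partner. Its capture agent is 0.247 equiv, so its free partner is 1.05, about its whole substrate charge. In that neighbour target peaks at 51.0%, and by 10.0 min over-reaction product holds 99.6% of the substrate.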